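**Assumption:** The SMILES has no stereodescriptor and the molecule has no stereocentre. The only possible stereo-element is the hindered C3–C3' axis, which the string does not define. I therefore take the target as the constitution drawn, formed racemic about that axis. Chiral-phase HPLC of 4 would separate the atropisomers if the axis proves configurationally stable.

## Retrosynthetic overview
1. The obvious cut, C3–C3' coupling of two 3-haloflavones (Ullmann or Suzuki), is not used. The crowded central bond is bought as the CH2–CH2 bond of 1,2-dibenzoylethane, which already holds Ph–C2–C3–C3'–C2'–Ph.
2. Cut both O1–C8a bonds (double intramolecular SNAr) to reach an acyclic tetraketone carrying two 2-fluorobenzoyl groups.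
3. Cut both C3–C4 bonds (two-directional double C-aroylation) to reach 1,4-diphenylbutane-1,4-dione plus 2 × 2-fluorobenzoyl chloride.
4. Ring order: all four benzene rings are purchased. Both γ-pyranone rings form last, in the same flask, and this turns the sp3–sp3 bond into the biaryl-type axis.

## Route

**Step 1**
Reactants: 1, 1,4-diphenylbutane-1,4-dione (1,2-dibenzoylethane); 2, 2-fluorobenzoyl chloride (2.6 equiv)
Product: 3, 2,3-dibenzoyl-1,4-bis(2-fluorophenyl)butane-1,4-dione (1,1,2,2-tetraaroylethane; dl/meso mixture at C2/C3, not separated)
Conditions: MgBr2·OEt2 (6 equiv), i-Pr2NEt (8 equiv), CH2Cl2, 0 °C → rt, 24 h, N2; cold aq. NH4Cl/citric acid work-up (no strong acid); crude carried forward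
Reagents that add atoms: 2-fluorobenzoyl chloride (compound 2), O=C(Cl)c1ccccc1F, two equivalents incorporated
Why: Proposed new method: Mg(II)/Hünig's-base soft enolisation keeps regenerating a chelated Mg enolate at whichever CH2 is still unacylated, while the non-enolisable aroyl chloride (no ketene pathway) survives in the same flask, and each C-aroylation is locked by capture of the new 1,3-diketone as its Mg diketonate, so no stoichiometric dianion or proton-quench problem arises; the closest known reaction type is the soft-enolisation crossed-Claisen C-acylation of simple aryl alkyl ketones with acid chlorides, here run twice on a 1,4-diketone, and the two new stereocentres are irrelevant because Step 2 erases both.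

**Step 2**
Reactants: 3, 2,3-dibenzoyl-1,4-bis(2-fluorophenyl)butane-1,4-dione
Product: 4, 3,3'-biflavone (2,2'-diphenyl-4H,4'H-[3,3'-bichromene]-4,4'-dione), the target
Conditions: Cs2CO3 (4 equiv), dry degassed DMF, 90 °C (to 110 °C if the mono-flavone persists), N2, 6–12 h
Reagents that add atoms: none
Why: The benzoyl-derived enolate oxygen of each 1,3-diketonate attacks the C–F carbon activated by the ortho ketone in a six-membered intramolecular SNAr O-arylation (the known metal-free chromone synthesis from 1-(2-haloaryl)-1,3-diketones), and loss of 2 HF makes both former stereocentres sp2 (C3/C3'), so no stereocentre remains and the axis forms racemically.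

Atom balance:
- Step 1: C16H14O2 + 2 C7H4ClFO − 2 HCl = C30H20F2O4 (3)
- Step 2: C30H20F2O4 − 2 HF = C30H18O4 (4)

## Compound list
1 | 1,4-diphenylbutane-1,4-dione | O=C(CCC(=O)c1ccccc1)c1ccccc1 | starting material
2 | 2-fluorobenzoyl chloride | O=C(Cl)c1ccccc1F | starting material
3 | 2,3-dibenzoyl-1,4-bis(2-fluorophenyl)butane-1,4-dione (dl/meso mixture) | O=C(c1ccccc1)C(C(=O)c1ccccc1F)C(C(=O)c1ccccc1F)C(=O)c1ccccc1 | intermediate
4 | 3,3'-biflavone | O=c1c(-c2c(-c3ccccc3)oc3ccccc3c2=O)c(-c2ccccc2)oc2ccccc12 | target

## Summary
Total step count: 2
Longest linear sequence: 2

The route has only two steps, so the three entries below are the three distinct failure points within them.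

1. **Step 1, the second aroylation stalls or gives O-acylation.** The reacting carbon sits next to the first diketonate and is hindered.
   Fallback: build 3 by a different bond. Acylate acetophenone with 2 to give 1-(2-fluorophenyl)-3-phenylpropane-1,3-dione. Then homocouple its sodium enolate oxidatively (NaH, 0.5 equiv I2, the classical tetraaroylethane synthesis) and rejoin at Step 2.
2. **Step 2, the tetraketone is diverted before the first SNAr.** Possible diversions are Paal–Knorr-type furan formation, retro-Claisen cleavage, or air oxidation to the tetraaroylethylene.
   Fallback: go ring by ring instead of two-directionally. Mono-aroylate 1 and close the first pyranone to give 3-phenacylflavone, which removes the doubly enolisable 1,4-diketone. Then aroylate its remaining CH2 and close the second ring.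
3. **Step 2, the second ring closure is too slow.** The crowded mono-flavone diketonate may accumulate.
   Fallback: reverse the polarity of ring closure with a double Baker–Venkataraman route.
   - Double Fries rearrangement of diphenyl succinate gives 1,4-bis(2-hydroxyphenyl)butane-1,4-dione.
   - Convert this to the dibenzoate, then carry out the base-induced double O→C benzoyl shift.
   - Finish by cyclodehydration through the 2-hydroxyflavanone hemiketals.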